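I counted before I trusted any simulation.

all flasks: substrate 0.20 M; initiator 10 mM
- amber: reagent 0.15 M; radical scavenger 1 mM; temperature 125 °C; run made earlier
- green: reagent 0.27 M; radical scavenger 1 mM; temperature 158 °C; run made earlier
- ochre: reagent 0.45 M; radical scavenger 1 mM; temperature 125 °C; run made earlier
- violet: reagent 0.20 M; radical scavenger 1.6 mM; temperature 158 °C; run made earlier
- larch: reagent 0.200 M; radical scavenger 1.0 mM; at 110 °C until 1.5 min, from then on at 170 °C; time 8.0 min
- ash: reagent 0.400 M; radical scavenger 1.5 mM; at 110 °C throughout; time 8.0 min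

- amber (time / min: target / %, substrate / %): 0.333: 0, 100.4; 0.667: 0, 99.5; 1.33: 0.2, 99.8; 2.00: 0.5, 99.7; 4.00: 0.1, 99.4
- green (time / s: target / %, substrate / %): 10.0: 0.6, 100.2; 12.0: 0.1, 99.2; 20.0: 3.0, 97.5; 30.0: 19.9, 79.4; 40.0: 34.0, 65.3
- ochre (time / min: target / %, substrate / %): 0.667: 0.1, 99.9; 1.33: 0.1, 99.9; 2.50: 0, 99.3; 3.00: 0.1, 99.4; 4.00: 0.5, 99.2
- violet (time / s: target / %, substrate / %): 10.0: 0.2, 99.7; 15.0: 0.6, 99.4; 20.0: 0.5, 99.5; 40.0: 14.5, 84.8

(scatter of a reading: 0.3 percentage points)

- the winner by amount of target, in percent of the substrate charged; "neither" if no more than 2 percentage points parts them (larch / ash / neither)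
- how much target is there at the end, in percent of the substrate charged: larch
- how much target is there at the end, in percent of the substrate charged: ash



Green's target climbed from 19.9% to 34.0% between 30.0 s and 40.0 s, and that line runs back to zero at 15.9 s. I called this reading the holding time (the induction period): the time a charge of radical scavenger keeps the chain down, taken, at one temperature, in proportion to that charge. Violet, with 1.6 mM, should then hold for 25.4 s, and its target still stood at 0.5% at 20.0 s. Amber's 1 mM held for at least 4.00 min at 125 °C, so I gave the holding time an apparent activation energy of at least 117 kJ mol⁻¹.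

Then I put the clocks in order, shortest first. At 170 °C, larch's charge of radical scavenger holds for about 6.54 s. Before that, the first 1.5 min of larch at 110 °C should use at most 9.35% of that charge. Next comes the life of the reagent once the chain runs: green's slope, taken as first order in reagent, gives 95.7 s at 158 °C. Larch's hot stretch of 383 s is longer than that life, 4.00 lifetimes at green's pace, so I expected about 98.2% target. Last comes ash: its charge should hold for at least 24.1 min, longer than its 8.0 min, so I expected its target to stay under the 0.5% that ochre read at 4.00 min.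

The forecast named larch, with 95% against 0.2%, and read the runs as “a radical chain held back until the scavenger is consumed”.

The simulation gave larch 96.7% and ash 0.210%, so the winner is larch. Ash still held 73.4% of its radical scavenger at 8.00 min; at a steady pace of use, that makes its holding time 30.1 min, longer than my floor of 24.1 min.

    2 first chain carrier → ended chains B (k = 4.50 × 10⁷ M⁻¹ s⁻¹, Ea = 19.0 kJ mol⁻¹)
    reagent + first chain carrier → target + second chain carrier (k = 12000 M⁻¹ s⁻¹, Ea = 35.0 kJ mol⁻¹)
    initiator → 2 initiating radical (k = 4.20 × 10⁻⁵ s⁻¹, Ea = 119 kJ mol⁻¹)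
    substrate + second chain carrier → released group + first chain carrier (k = 42000 M⁻¹ s⁻¹, Ea = 29.0 kJ mol⁻¹)
    second chain carrier + radical scavenger → ended chains C (k = 1.20 × 10⁸ M⁻¹ s⁻¹, Ea = 12.0 kJ mol⁻¹)
    substrate + initiating radical → capped initiator + first chain carrier (k = 3.60 × 10⁵ M⁻¹ s⁻¹, Ea = 18.0 kJ mol⁻¹)
    2 second chain carrier → ended chains A (k = 3.00 × 10⁸ M⁻¹ s⁻¹, Ea = 15.0 kJ mol⁻¹)
    2 substrate → homo dimer (k = 5.40 × 10⁻⁶ M⁻¹ s⁻¹, Ea = 109 kJ mol⁻¹)
    (constants at 110 °C)

Ash moved to 125 °C tests this. The line from that value to green's holding time has an apparent activation energy of 124 kJ mol⁻¹ and gives 6.95 min, shorter than the run, so the chain should start with about 1.05 min to go. The computed flask ends with 9.15% target and 0% of its radical scavenger.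

The readings were computed on assumed constants, and the scatter is random.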